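# Proposed synthesis of (R)-3,4-dimethoxy-2-methyl-5-(5-phenylpentyl)-5,6,7,8-tetrahydroquinoline 1-oxide (18)

Compounds are numbered 1 to 18 as in the steps and the compound list. Quinoline locants (N1, C2 to C8, C4a, C8a; side chain C1' to C5') are used for the target and for the atoms that become it.

## Analysis of the target

Compound 18 is a 5,6,7,8-tetrahydroquinoline 1-oxide in which ring A is a fully substituted pyridine (2-methyl, 3-methoxy, 4-methoxy, fused at C4a and C8a) and ring B is the saturated carbocycle made up of C5 to C8. The only stereocentre is C5, R-configured, benzylic to ring A and carrying the unbranched 5-phenylpentyl chain; with no second centre to relay from, the task is absolute control alone. C5 has no heteroatom and no neighbouring functional group in the target, and it lies peri to the C4 methoxy group, so it is electronically unbiased and crowded. The N-oxide is reducible and binds metals, which argues for introducing it last, whereas the free pyridine nitrogen, flanked by the C2 methyl group and C8, should be a poor ligand in the metal-catalysed steps. C4a and C8a must be functionalised differently on a pyridine that already bears three substituents. The plan rests on one feature: C5 is benzylic, and if C1'–C2' is a double bond it is also the substituted end of an allyl unit C5–C1'–C2'. C6, linked through C7 and C8 to C8a, can then be a stabilised carbanion that attacks this end, which forms C5–C6, closes ring B and creates the stereocentre in one catalyst-controlled event.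

## Retrosynthetic reasoning

**N–O bond (18 to 17).** The N-oxide is removed first in the retrosynthetic sense. It would coordinate or oxidise the iridium, palladium and ruthenium catalysts and would not survive dissolving-metal conditions. The forward step only has to oxidise a hindered but electron-rich pyridine nitrogen in a molecule with no other oxidisable group.

**C2'–C3' bond and the C1'–C2' unsaturation (17 to 16 to 14 and 15).** The chain is cut between C2' and C3' because a vinyl group on C5 is exactly what a branched allylic alkylation leaves behind. Cross-metathesis of 14 with 15 adds C3' to C5' and the phenyl ring in one step. The forward sequence must saturate the alkene of 16 without moving it into conjugation with ring A, which would destroy C5.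

**C6–S bonds (14 to 13).** Two sulfonyl groups are placed on C6 in the retrosynthetic direction. They make C6–H acidic enough for mild base, and both are removed in one reductive operation, which two ester groups would not allow.

**C5–C6 bond (13 to 12).** This is the central disconnection. Cutting C5–C6 opens ring B and removes the stereocentre. The forward reaction is an iridium-catalysed intramolecular allylic alkylation in which the C6 carbanion attacks the aryl-bearing end of the allyl unit. It is cut here because the catalyst's preference for the substituted terminus and the ring-size preference for six over eight point to the same carbon.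

**C2'–O carbonate bond and C6–C7 bond (12 to 11 to 9 and 10).** The carbonate comes from the allylic alcohol 11. The nucleophilic arm is disconnected at C6–C7, which corresponds to conjugate addition of 10 to the 2-vinylpyridine 9. This attaches the three-atom tether without any protecting group.

**C8a–C8 bond (9 to 7 and 8).** The vinyl group is disconnected from C8a as a cross-coupling of the 2-chloropyridine 7 with the vinylboronate 8. A 2-chloropyridine is an activated coupling partner and tolerates the free alcohol.

**C4a–C5 bond (7 to 6 to 4 and 5).** The allylic alcohol comes from the ester 6, and 6 from a Heck reaction of the iodide 4 with 5. Cutting here uses the difference between C–I and C–Cl to distinguish C4a from C8a: the iodide reacts first and the chloride is kept for the later vinylation.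

**C–I and C–Cl bonds (4 to 2 to 1).** The iodide at C4a is traced to the arylmagnesium species 3, formed at the one remaining ring C–H of 2, which lies between chlorine and methoxy. The chloride at C8a is traced to the N-oxide function of commercial 1, which activates its free alpha position. The N-oxide thus serves as a handle at the start and is put back at the end.

## Alternatives that were turned down

**Alternative 1:** Disconnection of ring A at C8a–C4a and C3–C4, with the pyridine made by cycloaddition. The forward key step heats 2-[(4R)-4-ethenyl-9-phenylnonyl]-5-ethoxy-4-methyl-1,3-oxazole A2. The oxazole ring of A2 reacts as an azadiene across its C2 and C5 with the tethered vinyl group, and the oxygen-bridged adduct aromatises by eliminating its alkoxy group to give (5R)-2-methyl-5-(5-phenylpentyl)-5,6,7,8-tetrahydroquinolin-3-ol A1.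
- For: both rings form in one metal-free step, and the stereocentre is set earlier in an open chain, away from the crowded peri position. On ring-construction economy and on independence from a hindered allyl–metal intermediate this alternative is stronger.
- Against: the terminal dienophile carbon arrives as C4–H, so A1 lacks the C4 oxygen. It would have to be introduced late on a pyridinol next to C5, followed by two O-methylations, one of them on a 4-pyridone-type tautomer where N-alkylation competes. The unactivated dienophile needs high temperature. The stereocentre of A2 carries a vinyl group and two alkyl chains that differ only far from the centre, so it needs its own asymmetric C–C bond formation; the chirality problem is moved, not solved.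
- Comparison: the chosen route starts from a pyridine that already carries the methyl and both methoxy groups, needs no oxidation of ring A, and uses one catalytic step for both ring closure and configuration.

**Alternative 2:** Disconnection of ring B at C4a–C5 and C7–C8, with the carbocycle made first and the pyridine later. In the forward key step tert-butyl 3-oxobutanoate A4 adds to (E)-8-phenyloct-2-enal A5 under iminium activation by a chiral secondary amine of the diarylprolinol silyl ether class, which sets C5. The methyl ketone derived from A4 then condenses with the aldehyde derived from A5 to give tert-butyl (6R)-2-oxo-6-(5-phenylpentyl)cyclohex-3-ene-1-carboxylate A3 as a mixture of C1 epimers.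
- For: the stereocentre comes from a well-understood face-shielding model, from the cheap achiral materials A4 and A5, in one metal-free operation. As a source of the C5 configuration this is at least as secure as the iridium step, and better precedented for simple alkyl substituents.
- Against: A3 contains nothing of ring A. A pyridine with 2-methyl, 3-methoxy and 4-methoxy groups would have to be grown on a beta-keto ester whose ester carbon must end as C4–OMe, which passes through pyridone-type intermediates with O- versus N-alkylation ambiguity. The future C5 (C6 of A3) is the Michael carbon beta to the keto ester, so basic or hot condensations risk retro-Michael opening back towards A4 and A5 and loss of configuration. The C7=C8 alkene must also be reduced. The steps after the key step clearly outnumber those of the chosen route.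
- Comparison: the chosen strategy keeps ring A intact from a commercial material and creates C5 late, after which it meets only neutral or reductive conditions.

**Alternative 3:** Disconnection at C7=C8 by ring-closing metathesis that selects between enantiotopic groups. In the forward key step 2-ethenyl-3-(hepta-1,6-dien-4-yl)-4,5-dimethoxy-6-methylpyridine A7 is treated with a chiral molybdenum imido alkylidene of the Mo(N-2,6-iPr2C6H3)(CHCMe2Ph)(biphenolate) type. One allyl arm closes onto the C8a vinyl group to give (R)-5-allyl-3,4-dimethoxy-2-methyl-5,6-dihydroquinoline A6.
- For: the precursor is achiral, the end game is short (chain extension, saturation, N-oxidation), and no activating groups have to be removed. In step count after the key step it equals or beats the chosen route.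
- Against: the two allyl arms of A7 form a 1,6-diene, so closure to a cyclopentene competes directly with the wanted closure onto the conjugated, ortho-hindered vinyl group, which is the least reactive olefin present. Ring-size preference therefore works against the plan. The catalyst must also distinguish two arms that differ only in their relation to a distant group, and it is Lewis acidic and sensitive. Building a diallylmethyl group on the crowded C4a costs several steps, and the later chain extension of A6 must spare the ring alkene.
- Comparison: in the chosen route catalyst preference and ring size both favour the same carbon, and the selectivity question is reduced to the enantioface alone.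

Key step: step 8

## Route

Assumption: the sense of induction of the cyclometallated iridium–phosphoramidite catalyst is taken from intermolecular alkylations of aryl-substituted allyl carbonates by stabilised carbanions, which points to the (Sa,S,S) ligand for (S)-13; if the ring closure follows the opposite sense, the enantiomeric ligand is used and nothing else changes.

L* = (Sa,S,S)-N,N-bis[1-(2-methoxyphenyl)ethyl]dinaphtho[2,1-d:1',2'-f][1,3,2]dioxaphosphepin-4-amine.

Step 1
Reactants: 1 3,4-dimethoxy-2-methylpyridine 1-oxide
Product: 2 6-chloro-3,4-dimethoxy-2-methylpyridine
Conditions: POCl3 (neat, 4 equiv), 90 °C; aq. Na2CO3 work-up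
Reagents that add atoms: phosphoryl chloride, O=P(Cl)(Cl)Cl
Why: Deoxygenative chlorination of a pyridine N-oxide: O-phosphorylation activates the ring, chloride adds at the only free alpha carbon (C2 carries the methyl group, C4 is blocked by methoxy) and loss of dichlorophosphate rearomatises. No amine base is added, so the anhydro-base pathway that leads to substitution on the 2-methyl group is not opened.

Step 2
Reactants: 2 6-chloro-3,4-dimethoxy-2-methylpyridine
Product: 4 2-chloro-3-iodo-4,5-dimethoxy-6-methylpyridine, via arylmagnesium chloride 3 (not isolated)
Conditions: TMPMgCl·LiCl (1.2 equiv), THF, −20 to 0 °C; then I2, −20 °C to rt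
Reagents that add atoms: iodine, II; TMPMgCl·LiCl (supplies MgCl to 3 only), CC1(C)CCCC(C)(C)N1[Mg]Cl.[Li+].[Cl-]
Why: Directed ortho-magnesiation of the single ring C–H, which is acidified and coordinated by the flanking chlorine and methoxy groups, followed by iodinolysis of the C–Mg bond. TMPMgCl·LiCl is used instead of a lithium amide because it metalates ring positions under coordination control and leaves the laterally acidic 2-methyl group alone.

Step 3
Reactants: 4 2-chloro-3-iodo-4,5-dimethoxy-6-methylpyridine; 5 methyl acrylate
Product: 6 methyl (E)-3-(2-chloro-4,5-dimethoxy-6-methylpyridin-3-yl)prop-2-enoate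
Conditions: Pd(OAc)2 (5 mol %), P(o-tol)3 (10 mol %), Et3N, DMF, 90 °C
Reagents that add atoms: none
Why: Heck reaction: zerovalent palladium inserts into the C–I bond much faster than into the C–Cl bond, so only the future C4a is alkenylated. Syn insertion and syn beta-hydride elimination give the E-enoate.

Step 4
Reactants: 6 methyl (E)-3-(2-chloro-4,5-dimethoxy-6-methylpyridin-3-yl)prop-2-enoate
Product: 7 (E)-3-(2-chloro-4,5-dimethoxy-6-methylpyridin-3-yl)prop-2-en-1-ol
Conditions: iBu2AlH (2.5 equiv), CH2Cl2, −78 °C; aq. KNaC4H4O6 work-up
Reagents that add atoms: none
Why: 1,2-Reduction of an alpha,beta-unsaturated ester to the allylic alcohol by iBu2AlH at low temperature; the aryl chloride and the alkene geometry are unaffected.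

Step 5
Reactants: 7 (E)-3-(2-chloro-4,5-dimethoxy-6-methylpyridin-3-yl)prop-2-en-1-ol; 8 4,4,5,5-tetramethyl-2-vinyl-1,3,2-dioxaborolane
Product: 9 (E)-3-(2-ethenyl-4,5-dimethoxy-6-methylpyridin-3-yl)prop-2-en-1-ol
Conditions: Pd(OAc)2 (3 mol %), SPhos (6 mol %), K3PO4, toluene/H2O, 90 °C
Reagents that add atoms: none
Why: Suzuki–Miyaura vinylation of an activated 2-chloropyridine; the electron-rich biaryl phosphine promotes oxidative addition into the hindered C–Cl bond and the free alcohol is tolerated. Compound 9 is used promptly because 2-vinylpyridines polymerise on storage.

Step 6
Reactants: 9 (E)-3-(2-ethenyl-4,5-dimethoxy-6-methylpyridin-3-yl)prop-2-en-1-ol; 10 bis(phenylsulfonyl)methane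
Product: 11 (E)-3-{2-[3,3-bis(phenylsulfonyl)propyl]-4,5-dimethoxy-6-methylpyridin-3-yl}prop-2-en-1-ol
Conditions: 10 (2 equiv), DBU (0.3 equiv), DMSO, 80 °C
Reagents that add atoms: none
Why: Michael addition (pyridylethylation) of a doubly stabilised carbanion to the 2-vinylpyridine, whose ring nitrogen stabilises the developing negative charge at C8; active methylene compounds of comparable acidity are known to add to vinylpyridines. The excess of 10 and the bulk of the monoalkylated product disfavour a second addition.

Step 7
Reactants: 11 (E)-3-{2-[3,3-bis(phenylsulfonyl)propyl]-4,5-dimethoxy-6-methylpyridin-3-yl}prop-2-en-1-ol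
Product: 12 methyl (E)-3-{2-[3,3-bis(phenylsulfonyl)propyl]-4,5-dimethoxy-6-methylpyridin-3-yl}allyl carbonate
Conditions: ClCO2Me (1.5 equiv), pyridine (3 equiv), DMAP (5 mol %), CH2Cl2, 0 °C
Reagents that add atoms: methyl chloroformate, COC(=O)Cl
Why: O-Acylation of the primary allylic alcohol. Pyridine is too weak a base to deprotonate the bis(sulfonyl)methine, so C6 is not acylated.

Step 8
Reactants: 12 methyl (E)-3-{2-[3,3-bis(phenylsulfonyl)propyl]-4,5-dimethoxy-6-methylpyridin-3-yl}allyl carbonate
Product: 13 (S)-5-ethenyl-3,4-dimethoxy-2-methyl-6,6-bis(phenylsulfonyl)-5,6,7,8-tetrahydroquinoline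
Conditions: [Ir(cod)Cl]2 (2.5 mol %), L* (5 mol %), 1,5,7-triazabicyclo[4.4.0]dec-5-ene (10 mol %), THF (0.02 M), 50 °C
Reagents that add atoms: none
Why: This is an iridium-catalysed intramolecular asymmetric allylic alkylation, the closest known type being the branched-selective cyclisation of allylic carbonates carrying a tethered stabilised carbanion under [Ir(cod)Cl]2/phosphoramidite catalysis. The cyclometallated complex of monovalent iridium ionises the carbonate of 12 to a syn-allyl complex of trivalent iridium spanning C5–C1'–C2'; the methyl carbonate anion loses CO2 and the methoxide formed removes the acidic C6–H. The bis(sulfonyl) carbanion then attacks C5 from the face opposite to iridium, forming C5–C6 and releasing the catalyst. Ring B closes in a 6-exo mode with respect to the allyl unit, and C1'=C2' ends outside the ring as the vinyl group. The configuration at C5 is controlled by the phosphoramidite, which decides which allyl face is bound to iridium; attack anti to the metal should then give the S centre. The step needs attack at the aryl-bearing terminus and not at C2', cyclisation and not oligomerisation, and one enantioface: the first is secured both by the preference of iridium for the substituted terminus and by the three-atom tether from C8a, which allows a six-membered ring whereas attack at C2' would require an eight-membered ring containing an E alkene; the second by high dilution; the third by the ligand, whose 2-methoxyphenyl variant is chosen because this ligand type is expected to give the more active and more selective catalyst for a demanding aryl-substituted allyl unit. The pyridine nitrogen, hemmed in by the C2 methyl group and C8, should not compete for the metal.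

Step 9
Reactants: 13 (S)-5-ethenyl-3,4-dimethoxy-2-methyl-6,6-bis(phenylsulfonyl)-5,6,7,8-tetrahydroquinoline
Product: 14 (S)-5-ethenyl-3,4-dimethoxy-2-methyl-5,6,7,8-tetrahydroquinoline
Conditions: Mg turnings (20 equiv, activated), MeOH, rt
Reagents that add atoms: none
Why: Reductive desulfonylation by electron transfer from magnesium: each C–S bond is cleaved through the sulfone radical anion, and the carbon fragment is reduced and protonated by methanol. The isolated vinyl group, the pyridine and the non-acidic C5–H are not involved, so the configuration is retained; this is the usual unmasking of a bis(sulfonyl)methyl group after allylic alkylation.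

Step 10
Reactants: 14 (S)-5-ethenyl-3,4-dimethoxy-2-methyl-5,6,7,8-tetrahydroquinoline; 15 pent-4-enylbenzene
Product: 16 (S)-3,4-dimethoxy-2-methyl-5-[(E)-5-phenylpent-1-enyl]-5,6,7,8-tetrahydroquinoline
Conditions: 15 (4 equiv), second-generation Grubbs catalyst RuCl2(=CHPh)(H2IMes)(PCy3) (5 mol %), 1,4-benzoquinone (10 mol %), CH2Cl2, 40 °C
Reagents that add atoms: none
Why: Olefin cross-metathesis between the allylically branched, slowly dimerising vinyl group of 14 and an excess of the unhindered terminal alkene 15; the E alkene should predominate and any Z isomer converges in step 11. 1,4-Benzoquinone suppresses ruthenium hydride-mediated double-bond migration that would endanger C5, and the flanked pyridine nitrogen is a poor ligand for ruthenium.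

Step 11
Reactants: 16 (S)-3,4-dimethoxy-2-methyl-5-[(E)-5-phenylpent-1-enyl]-5,6,7,8-tetrahydroquinoline
Product: 17 (R)-3,4-dimethoxy-2-methyl-5-(5-phenylpentyl)-5,6,7,8-tetrahydroquinoline
Conditions: H2 (3 atm), RhCl(PPh3)3 (5 mol %), toluene/EtOH, rt
Reagents that add atoms: none
Why: Homogeneous hydrogenation of the disubstituted alkene. RhCl(PPh3)3 is chosen over Pd/C because it does not readily move double bonds, so the allylic, benzylic C5 centre is not scrambled; the descriptor changes from S to R only through the priority rules.

Step 12
Reactants: 17 (R)-3,4-dimethoxy-2-methyl-5-(5-phenylpentyl)-5,6,7,8-tetrahydroquinoline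
Product: 18 (R)-3,4-dimethoxy-2-methyl-5-(5-phenylpentyl)-5,6,7,8-tetrahydroquinoline 1-oxide
Conditions: mCPBA (1.2 equiv), CH2Cl2, 0 °C to rt; aq. NaHCO3 work-up
Reagents that add atoms: 3-chloroperoxybenzoic acid, O=C(OO)c1cccc(Cl)c1
Why: N-Oxidation of an electron-rich pyridine by a peracid; no alkene or other oxidisable group remains, and C5 is not affected.

## Compound list

1 | 3,4-dimethoxy-2-methylpyridine 1-oxide | COc1cc[n+]([O-])c(C)c1OC | starting material
2 | 6-chloro-3,4-dimethoxy-2-methylpyridine | COc1cc(Cl)nc(C)c1OC | intermediate
3 | (2-chloro-4,5-dimethoxy-6-methylpyridin-3-yl)magnesium chloride (LiCl complex) | COc1c([Mg]Cl)c(Cl)nc(C)c1OC | intermediate (not isolated)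
4 | 2-chloro-3-iodo-4,5-dimethoxy-6-methylpyridine | COc1c(I)c(Cl)nc(C)c1OC | intermediate
5 | methyl acrylate | C=CC(=O)OC | starting material
6 | methyl (E)-3-(2-chloro-4,5-dimethoxy-6-methylpyridin-3-yl)prop-2-enoate | COC(=O)/C=C/c1c(OC)c(OC)c(C)nc1Cl | intermediate
7 | (E)-3-(2-chloro-4,5-dimethoxy-6-methylpyridin-3-yl)prop-2-en-1-ol | OC/C=C/c1c(OC)c(OC)c(C)nc1Cl | intermediate
8 | 4,4,5,5-tetramethyl-2-vinyl-1,3,2-dioxaborolane | C=CB1OC(C)(C)C(C)(C)O1 | starting material
9 | (E)-3-(2-ethenyl-4,5-dimethoxy-6-methylpyridin-3-yl)prop-2-en-1-ol | OC/C=C/c1c(OC)c(OC)c(C)nc1C=C | intermediate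
10 | bis(phenylsulfonyl)methane | O=S(=O)(CS(=O)(=O)c1ccccc1)c1ccccc1 | starting material
11 | (E)-3-{2-[3,3-bis(phenylsulfonyl)propyl]-4,5-dimethoxy-6-methylpyridin-3-yl}prop-2-en-1-ol | OC/C=C/c1c(OC)c(OC)c(C)nc1CCC(S(=O)(=O)c1ccccc1)S(=O)(=O)c1ccccc1 | intermediate
12 | methyl (E)-3-{2-[3,3-bis(phenylsulfonyl)propyl]-4,5-dimethoxy-6-methylpyridin-3-yl}allyl carbonate | COC(=O)OC/C=C/c1c(OC)c(OC)c(C)nc1CCC(S(=O)(=O)c1ccccc1)S(=O)(=O)c1ccccc1 | intermediate
13 | (S)-5-ethenyl-3,4-dimethoxy-2-methyl-6,6-bis(phenylsulfonyl)-5,6,7,8-tetrahydroquinoline | COc1c(OC)c(C)nc2c1[C@H](C=C)C(S(=O)(=O)c1ccccc1)(S(=O)(=O)c1ccccc1)CC2 | intermediate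
14 | (S)-5-ethenyl-3,4-dimethoxy-2-methyl-5,6,7,8-tetrahydroquinoline | COc1c(OC)c(C)nc2c1[C@H](C=C)CCC2 | intermediate
15 | pent-4-enylbenzene | C=CCCCc1ccccc1 | starting material
16 | (S)-3,4-dimethoxy-2-methyl-5-[(E)-5-phenylpent-1-enyl]-5,6,7,8-tetrahydroquinoline | COc1c(OC)c(C)nc2c1[C@H](/C=C/CCCc1ccccc1)CCC2 | intermediate
17 | (R)-3,4-dimethoxy-2-methyl-5-(5-phenylpentyl)-5,6,7,8-tetrahydroquinoline | COc1c(OC)c(C)nc2c1[C@H](CCCCCc1ccccc1)CCC2 | intermediate
18 | (R)-3,4-dimethoxy-2-methyl-5-(5-phenylpentyl)-5,6,7,8-tetrahydroquinoline 1-oxide | COc1c(OC)c(C)[n+]([O-])c2c1[C@H](CCCCCc1ccccc1)CCC2 | target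

## Step count and least certain steps

Total step count: 12. Longest linear sequence: 12 steps (1 to 18); 5, 8, 10 and 15 are commercial and enter directly.

**Step 8 (key step).** The ring closure may be slow or poorly selective. The allyl terminus sits on an aryl ring substituted at both ortho positions (the C4 methoxy group and the tether), which twists the ring out of conjugation and crowds the catalyst pocket, and the attacking carbanion is fully substituted. Either ionisation or the anti attack could stall, and a loosely bound allyl could erode the enantioselectivity.

Fallback: the allylation and the ring closure are separated, so that the unsubstituted carbanion performs the allylation and ring B is closed at C6–C7 instead. Starting from 7, acylation with methyl chloroformate and pyridine gives methyl (E)-3-(2-chloro-4,5-dimethoxy-6-methylpyridin-3-yl)allyl carbonate F1. Intermolecular alkylation of F1 with 10 under [Ir(cod)Cl]2/L*, a known branched-selective reaction of this nucleophile, gives (S)-3-[1,1-bis(phenylsulfonyl)but-3-en-2-yl]-2-chloro-4,5-dimethoxy-6-methylpyridine F2. Suzuki–Miyaura vinylation with 8 gives (S)-3-[1,1-bis(phenylsulfonyl)but-3-en-2-yl]-2-ethenyl-4,5-dimethoxy-6-methylpyridine F3. Treatment with DBU induces a 6-endo intramolecular Michael addition of the bis(sulfonyl) carbanion to the vinylpyridine, and the route is rejoined at 13 with the same number of steps.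

**Step 6.** The conjugate addition may be sluggish, because the carbanion of 10 is weakly nucleophilic and the two methoxy groups reduce the acceptor strength of the vinylpyridine. Prolonged heating invites polymerisation of the vinyl group and a second pyridylethylation.

Fallback: the C6–C7 bond is made by substitution at an sp3 carbon. Starting from 9, acylation gives methyl (E)-3-(2-ethenyl-4,5-dimethoxy-6-methylpyridin-3-yl)allyl carbonate F4. Hydroboration of the terminal vinyl group with 9-BBN-H, which is selective over the disubstituted alkene, gives methyl (E)-3-{2-[2-(9-borabicyclo[3.3.1]nonan-9-yl)ethyl]-4,5-dimethoxy-6-methylpyridin-3-yl}allyl carbonate F5. Oxidation with NaBO3·4H2O gives methyl (E)-3-[2-(2-hydroxyethyl)-4,5-dimethoxy-6-methylpyridin-3-yl]allyl carbonate F6. Mitsunobu alkylation of excess 10 with F6 (PPh3, diisopropyl azodicarboxylate, THF) rejoins the route at 12.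

**Step 1.** Chlorination may go astray by attack on the 2-methyl group after its deprotonation in the O-activated N-oxide, or by demethylation and chloride exchange at C4 under the hot acidic conditions.

Fallback: the alpha carbon is aminated and the amine exchanged for chlorine. Starting from 1, activation with Ts2O in the presence of tert-butylamine (PhCF3, 0 °C) gives N-tert-butyl-4,5-dimethoxy-6-methylpyridin-2-amine F7. CF3CO2H at 70 °C removes the tert-butyl group to give 4,5-dimethoxy-6-methylpyridin-2-amine F8. Diazotisation with NaNO2 in concentrated HCl (Sandmeyer-type chlorodediazoniation) rejoins the route at 2.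

**Step 2.** Metalation may occur at the laterally acidic 2-methyl group instead of the ring, or the ortho-chloro arylmagnesium species may decompose by elimination if the temperature rises.

Fallback: electrophilic aromatic iodination of 2 with N-iodosuccinimide and CF3SO3H in MeCN at the only open ring position, which is ortho to the C4 methoxy group. No base is involved, no new intermediate arises, and the route is rejoined at 4.

**Step 10.** Cross-metathesis may suffer from catalyst inhibition by the basic nitrogen, from slow turnover at the branched vinyl group next to the peri methoxy group, or from double-bond migration by ruthenium hydrides, which would erode C5.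

Fallback: the chain is attached by sp3–sp3 coupling, which also makes step 11 unnecessary. Starting from 14, hydroboration with 9-BBN-H gives (R)-5-[2-(9-borabicyclo[3.3.1]nonan-9-yl)ethyl]-3,4-dimethoxy-2-methyl-5,6,7,8-tetrahydroquinoline F9. Alkyl–alkyl Suzuki–Miyaura coupling of F9 with (3-bromopropyl)benzene (Pd(OAc)2, PCy3, K3PO4·H2O, THF, rt) rejoins the route at 17.

## Further compounds

F1 | step 8 | methyl (E)-3-(2-chloro-4,5-dimethoxy-6-methylpyridin-3-yl)allyl carbonate | COC(=O)OC/C=C/c1c(OC)c(OC)c(C)nc1Cl
F2 | step 8 | (S)-3-[1,1-bis(phenylsulfonyl)but-3-en-2-yl]-2-chloro-4,5-dimethoxy-6-methylpyridine | COc1c(OC)c(C)nc(Cl)c1[C@H](C=C)C(S(=O)(=O)c1ccccc1)S(=O)(=O)c1ccccc1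
F3 | step 8 | (S)-3-[1,1-bis(phenylsulfonyl)but-3-en-2-yl]-2-ethenyl-4,5-dimethoxy-6-methylpyridine | COc1c(OC)c(C)nc(C=C)c1[C@H](C=C)C(S(=O)(=O)c1ccccc1)S(=O)(=O)c1ccccc1
F4 | step 6 | methyl (E)-3-(2-ethenyl-4,5-dimethoxy-6-methylpyridin-3-yl)allyl carbonate | COC(=O)OC/C=C/c1c(OC)c(OC)c(C)nc1C=C
F5 | step 6 | methyl (E)-3-{2-[2-(9-borabicyclo[3.3.1]nonan-9-yl)ethyl]-4,5-dimethoxy-6-methylpyridin-3-yl}allyl carbonate | COC(=O)OC/C=C/c1c(OC)c(OC)c(C)nc1CCB1C2CCCC1CCC2
F6 | step 6 | methyl (E)-3-[2-(2-hydroxyethyl)-4,5-dimethoxy-6-methylpyridin-3-yl]allyl carbonate | COC(=O)OC/C=C/c1c(OC)c(OC)c(C)nc1CCO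
F7 | step 1 | N-tert-butyl-4,5-dimethoxy-6-methylpyridin-2-amine | COc1cc(NC(C)(C)C)nc(C)c1OC
F8 | step 1 | 4,5-dimethoxy-6-methylpyridin-2-amine | COc1cc(N)nc(C)c1OC
F0 | step 2 | none | none
F9 | step 10 | (R)-5-[2-(9-borabicyclo[3.3.1]nonan-9-yl)ethyl]-3,4-dimethoxy-2-methyl-5,6,7,8-tetrahydroquinoline | COc1c(OC)c(C)nc2c1[C@H](CCB1C3CCCC1CCC3)CCC2
A1 | alternative 1 | (5R)-2-methyl-5-(5-phenylpentyl)-5,6,7,8-tetrahydroquinolin-3-ol | Cc1nc2CCC[C@@H](CCCCCc3ccccc3)c2cc1O
A2 | alternative 1 | 2-[(4R)-4-ethenyl-9-phenylnonyl]-5-ethoxy-4-methyl-1,3-oxazole | CCOc1oc(CCC[C@H](C=C)CCCCCc2ccccc2)nc1C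
A3 | alternative 2 | tert-butyl (6R)-2-oxo-6-(5-phenylpentyl)cyclohex-3-ene-1-carboxylate (C1 epimers) | O=C1C=CC[C@@H](CCCCCc2ccccc2)C1C(=O)OC(C)(C)C
A4 | alternative 2 | tert-butyl 3-oxobutanoate | CC(=O)CC(=O)OC(C)(C)C
A5 | alternative 2 | (E)-8-phenyloct-2-enal | O=C/C=C/CCCCCc1ccccc1
A6 | alternative 3 | (R)-5-allyl-3,4-dimethoxy-2-methyl-5,6-dihydroquinoline | COc1c(OC)c(C)nc2c1[C@H](CC=C)CC=C2
A7 | alternative 3 | 2-ethenyl-3-(hepta-1,6-dien-4-yl)-4,5-dimethoxy-6-methylpyridine | C=CCC(CC=C)c1c(OC)c(OC)c(C)nc1C=C
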